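**Remark on the chemistry.** Alkene 5 is expected as a mainly Z mixture of geometric isomers and is used as such, because step 3 removes the double bond. Methyl 2-bromo-6-methylbenzoate (7) is taken as a catalogue compound.

## Analysis of the target

The target (19) is 6-hydroxy-8-(2-hydroxy-4-methoxy-6-pentylphenoxy)-3-pentyl-1H-isochromen-1-one. Its benzenoid ring A (C4a, C5 to C8, C8a) is fused to a 3-pentyl pyranone, and the C8 oxygen carries a second benzene ring B (C1' to C6'). There is no stereocentre and no stereogenic double bond; the only non-aromatic C=C is the ring-bound C3=C4 bond of the enol lactone. The enol lactone is opened by alkoxide or hydroxide and can be saturated at C3=C4. The two phenols differ in acidity (C6-OH para to the lactone carbonyl, C2'-OH on an electron-rich ring), and ring B, with oxygen at C1' and C4', is easily oxidised. The synthesis is hard for three reasons: both benzene rings are 1,2,3,5-tetrasubstituted; three oxygens must end in three different states (C6 OH, C2' OH, C4' OMe); and the diaryl ether is flanked on both sides (C8a on ring A, C2' and C6' on ring B). The strategy rests on one feature. Without the C6 and C4' oxygens each ring is 1,2,3-trisubstituted, and C6–H and C4'–H are then the only aromatic C–H bonds with no ortho substituent. C5–H and C7–H lie beside C4a and the C8 oxygen, and C3'–H and C5'–H lie beside the C2' oxygen and the C6' pentyl group. A sterically governed C–H functionalisation can therefore place both oxygens in one operation.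

## Retrosynthetic reasoning

**19 back to 17.** The O2–C3 bond of the lactone and the two acetal O–C bonds are cut, giving keto ester 17 (through diphenol 18). Acid is chosen for the forward step because it frees both phenols and closes the enol lactone through the enol oxygen. Base could instead send the other ketone enolate onto the ester carbon and give a naphthalenediol.

**17 back to 12 and 14.** The C3–C4 bond is cut between the benzylic carbon and the ketone carbon. The ortho ester acidifies the methyl group of toluate 12, so its lateral anion 15 can be acylated. Amide 14 (one step from 13) holds the adduct 16 as a chelate, so the reaction stops at the ketone. The cut is made here because it reduces ring A to a toluate: the methyl group is inert in all earlier steps and is the third substituent that makes ring A 1,2,3-substituted.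

**12 back to 10 through 11.** Only O–C bonds of a methyl ether and an acetal are removed. The forward steps must tell the two new phenols of 10 apart, and acidity is the handle: the ring A hydroxyl is para to the ester, the ring B hydroxyl sits on an alkoxy-rich ring.

**10 back to 8 (through 9).** The C6–O and C4'–O bonds are traced back to C–H bonds. This is the central disconnection: it turns two 1,2,3,5-tetrasubstituted rings into two 1,2,3-trisubstituted rings, whose halves are simple. The forward reaction has to borylate each ring exactly once, at the single unflanked C–H bond, and then oxidise both C–B bonds.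

**8 back to 6 and 7.** The C8–O bond on the ring A side is cut. Ring A is the electrophile because the bromide of 7 has one ortho neighbour and an activating ortho ester; the reverse polarity would need oxidative addition at a di-ortho-substituted halide. A fluoride displacement was weighed and dropped. The ester is forced out of the ring plane by its two ortho neighbours and cannot stabilise the anionic adduct, and a hindered phenoxide would sooner demethylate the ester. Copper catalysis does not depend on that activation.

**6 back to 1 and 3 (through 5, 4 and 2).** The pentyl chain is cut at its first C–C bond beyond the benzylic carbon, as a Wittig olefination of aldehyde 2 with ylide 4 followed by hydrogenation. The acetal is placed at the aldehyde stage, on 1. There the formyl group distinguishes the two hydroxyls electronically, whereas after chain installation only the bulk of a flanking pentyl group would distinguish them.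

## Alternatives that were turned down

**Alternative 1: ring B assembled as a cyclohexane-1,3-dione.**
- Disconnection: C1'–C6' and C3'–C4' of ring B.
- Forward key step: an alkoxide base adds aryloxyacetone A1, through its aryloxy-bearing carbon, to the β-carbon of methyl (E)-oct-2-enoate A2. The methyl carbon then closes onto the ester (Michael addition, then Claisen closure) to give dione A3 (racemic trans; both stereocentres vanish on aromatisation). Dehydrogenation and O-methylation would complete ring B.
- For: the ether oxygen is installed by an unhindered phenol alkylation, which is stronger than step 4 of the chosen route. The pentyl group and both ring B oxygens arrive with A1 and A2, and no precious metal is needed.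
- Against: the donor must react at its more hindered, oxygen-bearing α-carbon. Reaction at the methyl carbon leads to a 2-aryloxy-5-pentyl dione and the wrong arene. A β-alkyl enoate is a poor acceptor for such an enolate. The aromatisation is an oxidation next to electron-rich ring A, the C2' and C4' oxygens must still be told apart, and the diethylamide must later become the lactone.
- Comparison: three uncertain operations reach what the chosen route reaches with one sterically dictated C–H functionalisation and one acidity-based protection, and the sequence is longer.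

**Alternative 2: pyranone by carboxylate-directed C–H annulation.**
- Disconnection: C4a–C4 and O2–C3.
- Forward key step: a Cp*-ligated trivalent rhodium catalyst metalates the only free ortho C–H bond of acid A4 (the future C4a). The rhodacycle inserts the carbene unit of sulfoxonium ylide A5, and the keto acid cyclodehydrates to the dibenzyl ether A6 of 19. Debenzylation would finish.
- For: the pyranone forms in one catalytic step, without strong base or a final acid step on acetals, and its regiochemistry is fixed. On this point it is stronger than steps 9 and 10.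
- Against: A4 must already contain every oxygen of both rings. The 1,2,3,5-substituted ring B phenol and the hindered ether would have to be made by classical means, which is the hard part of the target. Hydrogenolysis of two benzyl ethers beside the C3=C4 bond also risks saturation.
- Comparison: the chosen strategy spends its one uncertain step on the arene oxygenation, where the target is hard, and accepts a conventional pyranone construction in exchange.

**Alternative 3: ring B by vinylketene and alkyne benzannulation.**
- Disconnection: C2'–C3', C4'–C5' and C1'–C2'.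
- Forward key step: irradiation of diazo ketone A7 triggers a Wolff rearrangement to an aryloxy-substituted ketene. This undergoes (2+2) cycloaddition with methoxyacetylene A8, four-electron ring opening and six-electron electrocyclisation, giving phenol A9 after tautomerisation.
- For: all three oxygens are differentiated by construction, which is clearly stronger than step 6. The polarity of the ynol ether fixes the ring B pattern.
- Against: A7 is a β-aryloxy enone diazo ketone that itself needs several uncertain steps. A8 is volatile and unstable. The photochemical diazo step scales poorly, and the electron-rich ketene may dimerise. A9 still needs the same lateral metalation endgame.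
- Comparison: the chosen route reaches the equivalent intermediate 12 from catalogue arenes in seven steps with robust reagents. Its price is the acidity-based differentiation in step 6.

Key step: step 5

## Route

Step 1
Reactants: 1 2,3-dihydroxybenzaldehyde
Product: 2 2-hydroxy-3-(methoxymethoxy)benzaldehyde
Conditions: NaH (2.2 equiv), DMF–THF, 0 °C; MOMCl (1.0 equiv), 0 °C to rt; aq. NH4Cl
Reagents that add atoms: chloromethyl methyl ether (MOMCl), COCCl
Why: Regioselective Williamson-type O-alkylation of the dianion: the C2 phenoxide is delocalised into and chelated by the formyl group, so the C3 phenoxide is the more nucleophilic site and takes the single equivalent of electrophile, which fixes early which oxygen later becomes the diaryl ether.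

Step 2
Reactants: 2 2-hydroxy-3-(methoxymethoxy)benzaldehyde; 3 butyltriphenylphosphonium bromide
Product: 5 2-(methoxymethoxy)-6-[(1Z)-pent-1-en-1-yl]phenol (major isomer of an E/Z mixture), via butylidenetriphenylphosphorane 4 (not isolated)
Conditions: 3 (1.3 equiv), KOtBu (2.4 equiv), THF, 0 °C; then 2, 0 °C to rt
Reagents that add atoms: none
Why: Wittig olefination with a non-stabilised ylide; the surplus base turns the phenol into its phenoxide, which the ylide tolerates, and the alkene geometry needs no control because step 3 removes the double bond.

Step 3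
Reactants: 5 2-(methoxymethoxy)-6-[(1Z)-pent-1-en-1-yl]phenol (E/Z mixture)
Product: 6 2-(methoxymethoxy)-6-pentylphenol
Conditions: H2 (1 atm), 10% Pd/C, EtOAc, rt
Reagents that add atoms: none
Why: Heterogeneous catalytic hydrogenation of a disubstituted styrenyl alkene; the acetal and the aryl C–O bonds are inert in neutral ethyl acetate.

Step 4
Reactants: 6 2-(methoxymethoxy)-6-pentylphenol; 7 methyl 2-bromo-6-methylbenzoate
Product: 8 methyl 2-[2-(methoxymethoxy)-6-pentylphenoxy]-6-methylbenzoate
Conditions: CuI (10 mol%), picolinic acid (20 mol%), K3PO4 (2 equiv), DMSO, 90 °C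
Reagents that add atoms: none
Why: Ullmann-type copper-catalysed C–O coupling with a picolinate ligand, a system suited to di-ortho-substituted phenols; the ortho ester assists oxidative addition at the bromide, and the doubly flanked ester resists attack by phenoxide or phosphate.

Step 5
Reactants: 8 methyl 2-[2-(methoxymethoxy)-6-pentylphenoxy]-6-methylbenzoate
Product: 10 methyl 4-hydroxy-2-[4-hydroxy-2-(methoxymethoxy)-6-pentylphenoxy]-6-methylbenzoate, via bis(pinacolboronate) 9 (not isolated)
Conditions: [Ir(OMe)(cod)]2 (3 mol%), 4,4'-di-tert-butyl-2,2'-bipyridine (6 mol%), B2pin2 (2.2 equiv), THF, 80 °C; evaporate; KHSO5 (Oxone, 2KHSO5·KHSO4·K2SO4; 2.5 equiv KHSO5), acetone–H2O, 0 °C to rt, 15 min; aq. NaHSO3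
Reagents that add atoms: bis(pinacolato)diboron, CC1(C)OB(OC1(C)C)B1OC(C)(C)C(C)(C)O1 (the boron of 9); potassium peroxymonosulfate, [K+].[O-]S(=O)(=O)OO (the two new oxygens of 10)
Why: The monovalent iridium precatalyst, the bipyridine and B2pin2 form a trivalent iridium tris(boryl) complex, which cleaves an aryl C–H bond and releases the aryl boronate by C–B reductive elimination, the HBpin by-product being recycled. The closest known reaction type is the sterically controlled iridium-catalysed borylation of 1,2,3-trisubstituted arenes at C5, followed by oxidation of the aryl boronate to the phenol with peroxymonosulfate in aqueous acetone. The crowded tris(boryl) centre does not reach a C–H bond with an ortho substituent; ring A of 8 offers only C4–H of the benzoate (C6 of the isocoumarin) and ring B only C4'–H, the other four aromatic C–H bonds lying beside the aryloxy oxygen, the acetal oxygen, the methyl group or the pentyl group. The step needs site selectivity on each ring and complete reaction on both; the electron-poorer ring A should react first, and the excess of diboron and the temperature are meant to carry the electron-rich ring B through. Benzylic and acetal C–H bonds react far more slowly with this ligand, and the twisted, doubly flanked ester cannot direct an ortho borylation. In the oxidation the peroxide oxygen adds to boron, the aryl group migrates from boron to oxygen at the same carbon, and hydrolysis gives the phenol; a short, cold exposure limits acetal hydrolysis and further oxidation of the ring B phenol. No ring is closed and no stereocentre is formed; two C–O bonds are made.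

Step 6
Reactants: 10 methyl 4-hydroxy-2-[4-hydroxy-2-(methoxymethoxy)-6-pentylphenoxy]-6-methylbenzoate
Product: 11 methyl 2-[4-hydroxy-2-(methoxymethoxy)-6-pentylphenoxy]-4-(methoxymethoxy)-6-methylbenzoate
Conditions: K2CO3 (1.0 equiv), MOMCl (1.05 equiv), acetone, 0 °C
Reagents that add atoms: chloromethyl methyl ether (MOMCl), COCCl
Why: Acidity-controlled Williamson-type O-alkylation: with one equivalent of carbonate mainly the ring A hydroxyl (para to the ester, meta to the aryloxy group) is ionised, so the acetal should form there, as in the usual selective protection of the hydroxyl para to a carbonyl group in dihydroxy aryl ketones and esters.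

Step 7
Reactants: 11 methyl 2-[4-hydroxy-2-(methoxymethoxy)-6-pentylphenoxy]-4-(methoxymethoxy)-6-methylbenzoate
Product: 12 methyl 4-(methoxymethoxy)-2-[4-methoxy-2-(methoxymethoxy)-6-pentylphenoxy]-6-methylbenzoate
Conditions: MeI (1.5 equiv), K2CO3 (2 equiv), DMF, rt
Reagents that add atoms: iodomethane, CI
Why: Williamson methylation of the only remaining phenol; the hindered methyl ester and both acetals are stable to carbonate.

Step 8
Reactants: 13 hexanoyl chloride
Product: 14 N-methoxy-N-methylhexanamide
Conditions: MeNHOMe·HCl (1.1 equiv), Et3N (2.2 equiv), CH2Cl2, 0 °C to rt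
Reagents that add atoms: N,O-dimethylhydroxylamine hydrochloride, CNOC.Cl
Why: N-acylation of an amine by an acid chloride, giving the Weinreb amide needed for a clean single acylation in step 9.

Step 9
Reactants: 12 methyl 4-(methoxymethoxy)-2-[4-methoxy-2-(methoxymethoxy)-6-pentylphenoxy]-6-methylbenzoate; 14 N-methoxy-N-methylhexanamide
Product: 17 methyl 4-(methoxymethoxy)-2-[4-methoxy-2-(methoxymethoxy)-6-pentylphenoxy]-6-(2-oxoheptyl)benzoate, via lithiated toluate 15 (not isolated), via tetrahedral lithium adduct 16 (not isolated)
Conditions: LiN(iPr)2 (1.2 equiv), THF, −78 °C, 30 min; 14 (1.3 equiv), −78 to −40 °C; aq. NH4Cl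
Reagents that add atoms: none
Why: Lateral lithiation of an ortho-toluate followed by Weinreb ketone synthesis: the amide base removes the benzylic proton conjugated to the ester rather than adding to the doubly flanked ester, and the chelated adduct 16 survives until the quench, so no second addition and no enolate chemistry of the ketone occurs in the flask.

Step 10
Reactants: 17 methyl 4-(methoxymethoxy)-2-[4-methoxy-2-(methoxymethoxy)-6-pentylphenoxy]-6-(2-oxoheptyl)benzoate
Product: 19 6-hydroxy-8-(2-hydroxy-4-methoxy-6-pentylphenoxy)-3-pentyl-1H-isochromen-1-one (the target), via diphenol keto ester 18 (not isolated)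
Conditions: conc. HCl (3 equiv), MeOH, 50 °C; evaporate; TsOH·H2O (0.2 equiv), toluene, 90 °C
Reagents that add atoms: none
Why: Acid-catalysed acetal cleavage in methanol, which traps the methoxymethyl unit as dimethoxymethane, followed by acid-catalysed 6-exo-trig enol lactonisation of the aryl-conjugated enol onto the ester with loss of methanol, driven in toluene where no alcohol competes.

## Compound list

1 | 2,3-dihydroxybenzaldehyde | O=Cc1cccc(O)c1O | starting material
2 | 2-hydroxy-3-(methoxymethoxy)benzaldehyde | O=Cc1cccc(OCOC)c1O | intermediate
3 | butyltriphenylphosphonium bromide | CCCC[P+](c1ccccc1)(c1ccccc1)c1ccccc1.[Br-] | starting material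
4 | butylidenetriphenylphosphorane (not isolated) | CCCC=P(c1ccccc1)(c1ccccc1)c1ccccc1 | intermediate
5 | 2-(methoxymethoxy)-6-[(1Z)-pent-1-en-1-yl]phenol (major isomer of an E/Z mixture) | CCC/C=C\c1cccc(OCOC)c1O | intermediate
6 | 2-(methoxymethoxy)-6-pentylphenol | CCCCCc1cccc(OCOC)c1O | intermediate
7 | methyl 2-bromo-6-methylbenzoate | COC(=O)c1c(C)cccc1Br | starting material
8 | methyl 2-[2-(methoxymethoxy)-6-pentylphenoxy]-6-methylbenzoate | COC(=O)c1c(C)cccc1Oc1c(OCOC)cccc1CCCCC | intermediate
9 | methyl 2-[2-(methoxymethoxy)-6-pentyl-4-(4,4,5,5-tetramethyl-1,3,2-dioxaborolan-2-yl)phenoxy]-6-methyl-4-(4,4,5,5-tetramethyl-1,3,2-dioxaborolan-2-yl)benzoate (not isolated) | COC(=O)c1c(C)cc(B2OC(C)(C)C(C)(C)O2)cc1Oc1c(OCOC)cc(B2OC(C)(C)C(C)(C)O2)cc1CCCCC | intermediate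
10 | methyl 4-hydroxy-2-[4-hydroxy-2-(methoxymethoxy)-6-pentylphenoxy]-6-methylbenzoate | COC(=O)c1c(C)cc(O)cc1Oc1c(OCOC)cc(O)cc1CCCCC | intermediate
11 | methyl 2-[4-hydroxy-2-(methoxymethoxy)-6-pentylphenoxy]-4-(methoxymethoxy)-6-methylbenzoate | COC(=O)c1c(C)cc(OCOC)cc1Oc1c(OCOC)cc(O)cc1CCCCC | intermediate
12 | methyl 4-(methoxymethoxy)-2-[4-methoxy-2-(methoxymethoxy)-6-pentylphenoxy]-6-methylbenzoate | COC(=O)c1c(C)cc(OCOC)cc1Oc1c(OCOC)cc(OC)cc1CCCCC | intermediate
13 | hexanoyl chloride | CCCCCC(=O)Cl | starting material
14 | N-methoxy-N-methylhexanamide | CCCCCC(=O)N(C)OC | intermediate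
15 | benzylic lithium derivative of 12 (not isolated) | [Li]Cc1cc(OCOC)cc(Oc2c(OCOC)cc(OC)cc2CCCCC)c1C(=O)OC | intermediate
16 | lithium alkoxide adduct of 15 and 14 (not isolated; racemic, the centre is lost on collapse) | CCCCCC(O[Li])(Cc1cc(OCOC)cc(Oc2c(OCOC)cc(OC)cc2CCCCC)c1C(=O)OC)N(C)OC | intermediate
17 | methyl 4-(methoxymethoxy)-2-[4-methoxy-2-(methoxymethoxy)-6-pentylphenoxy]-6-(2-oxoheptyl)benzoate | CCCCCC(=O)Cc1cc(OCOC)cc(Oc2c(OCOC)cc(OC)cc2CCCCC)c1C(=O)OC | intermediate
18 | methyl 4-hydroxy-2-(2-hydroxy-4-methoxy-6-pentylphenoxy)-6-(2-oxoheptyl)benzoate (not isolated) | CCCCCC(=O)Cc1cc(O)cc(Oc2c(O)cc(OC)cc2CCCCC)c1C(=O)OC | intermediate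
19 | 6-hydroxy-8-(2-hydroxy-4-methoxy-6-pentylphenoxy)-3-pentyl-1H-isochromen-1-one | CCCCCc1cc2cc(O)cc(Oc3c(O)cc(OC)cc3CCCCC)c2c(=O)o1 | target

## Step count and least certain steps

Total: 10 steps. Longest linear sequence: 9 steps (steps 1 to 7, 9 and 10); step 8 is a one-step side branch.

**Step 5 (key step).** The second borylation, on the electron-rich and crowded ring B, may stall. The new ring B phenol, which is para to the ether oxygen, may be oxidised further by peroxymonosulfate, and the acidic oxidant may hydrolyse the acetal.
Fallback, from 6 to 12, with the ring B oxygen installed classically and a single borylation left on ring A: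
- Phenol 6 is brominated para to the free hydroxyl (NBS, MeCN, 0 °C) to give 4-bromo-2-(methoxymethoxy)-6-pentylphenol F1.
- Copper-mediated methoxylation (NaOMe, CuBr, DMF–MeOH, 110 °C) gives 4-methoxy-2-(methoxymethoxy)-6-pentylphenol F2.
- Coupling with 7 under the conditions of step 4 gives methyl 2-[4-methoxy-2-(methoxymethoxy)-6-pentylphenoxy]-6-methylbenzoate F3, in which ring B has no unflanked C–H bond left.
- Borylation under the conditions of step 5 then gives only the ring A boronate, methyl 2-[4-methoxy-2-(methoxymethoxy)-6-pentylphenoxy]-6-methyl-4-(4,4,5,5-tetramethyl-1,3,2-dioxaborolan-2-yl)benzoate F4.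
- Oxidation with KHSO5 gives methyl 4-hydroxy-2-[4-methoxy-2-(methoxymethoxy)-6-pentylphenoxy]-6-methylbenzoate F5.
- MOMCl and iPr2NEt in CH2Cl2 convert F5 into 12, by-passing steps 5 to 7.

**Step 6.** Site discrimination may be lost. The ring B phenoxide, once formed, is the more nucleophilic, and alkylation of both phenols or of the wrong one would follow.
Fallback, from 10 to 11, with discrimination moved to an acyl transfer that depends on leaving-group ability:
- Ac2O and pyridine give methyl 4-acetoxy-2-[4-acetoxy-2-(methoxymethoxy)-6-pentylphenoxy]-6-methylbenzoate F6.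
- Hydrazine acetate (1.1 equiv, DMF, 0 °C) should cleave the ring A acetate, whose phenoxide is the better leaving group, giving methyl 2-[4-acetoxy-2-(methoxymethoxy)-6-pentylphenoxy]-4-hydroxy-6-methylbenzoate F7.
- MOMCl and iPr2NEt give methyl 2-[4-acetoxy-2-(methoxymethoxy)-6-pentylphenoxy]-4-(methoxymethoxy)-6-methylbenzoate F8.
- K2CO3 in MeOH removes the remaining acetate and returns 11.

**Step 9.** Proton transfer from the α-methylene of 14 to the benzylic anion may quench 15, and 15 may condense with the ester of unreacted 12.
Fallback, from 12 to 17, by aldol addition and oxidation: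
- Anion 15 is generated as in step 9 and treated at −78 °C with hexanal F9.
- A cold quench with acetic acid, before the alkoxide can lactonise, gives methyl 2-(2-hydroxyheptyl)-4-(methoxymethoxy)-6-[4-methoxy-2-(methoxymethoxy)-6-pentylphenoxy]benzoate F10 (racemic).
- Dess–Martin periodinane in CH2Cl2 oxidises F10 to 17.

**Step 10.** The liberated methoxymethyl unit may be captured by the electron-rich ring B. Lactonisation may be incomplete, or the acyl group may transfer to the C2' hydroxyl to form a seven-membered lactone.
Fallback, from 17 to 19, with the ring closed before the phenols are exposed: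
- LiN(SiMe3)2 (THF, −78 to 0 °C) forms the aryl-conjugated enolate at the benzylic methylene, whose oxygen acylates on the ester to give 6-(methoxymethoxy)-8-[4-methoxy-2-(methoxymethoxy)-6-pentylphenoxy]-3-pentyl-1H-isochromen-1-one F11.
- HCl in MeOH at 40 °C then removes both acetals from the stable isocoumarin and gives 19.

**Step 4.** The di-ortho-substituted phenoxide may couple slowly, and protodebromination of 7 may take over.
Fallback, from 6 to 8, by nucleophilic aromatic substitution on a planar, strongly activating formyl arene:
- Phenol 6 and 2-fluoro-6-methylbenzaldehyde F12 (K2CO3, DMF, 110 °C) give 2-[2-(methoxymethoxy)-6-pentylphenoxy]-6-methylbenzaldehyde F13.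
- Pinnick oxidation (NaClO2, NaH2PO4, 2-methyl-2-butene, tBuOH–H2O) gives 2-[2-(methoxymethoxy)-6-pentylphenoxy]-6-methylbenzoic acid F14.
- MeI and K2CO3 in DMF esterify F14 to 8.

## Further compounds

F1 | step 5 | 4-bromo-2-(methoxymethoxy)-6-pentylphenol | CCCCCc1cc(Br)cc(OCOC)c1O
F2 | step 5 | 4-methoxy-2-(methoxymethoxy)-6-pentylphenol | CCCCCc1cc(OC)cc(OCOC)c1O
F3 | step 5 | methyl 2-[4-methoxy-2-(methoxymethoxy)-6-pentylphenoxy]-6-methylbenzoate | COC(=O)c1c(C)cccc1Oc1c(OCOC)cc(OC)cc1CCCCC
F4 | step 5 | methyl 2-[4-methoxy-2-(methoxymethoxy)-6-pentylphenoxy]-6-methyl-4-(4,4,5,5-tetramethyl-1,3,2-dioxaborolan-2-yl)benzoate | COC(=O)c1c(C)cc(B2OC(C)(C)C(C)(C)O2)cc1Oc1c(OCOC)cc(OC)cc1CCCCC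
F5 | step 5 | methyl 4-hydroxy-2-[4-methoxy-2-(methoxymethoxy)-6-pentylphenoxy]-6-methylbenzoate | COC(=O)c1c(C)cc(O)cc1Oc1c(OCOC)cc(OC)cc1CCCCC
F6 | step 6 | methyl 4-acetoxy-2-[4-acetoxy-2-(methoxymethoxy)-6-pentylphenoxy]-6-methylbenzoate | COC(=O)c1c(C)cc(OC(C)=O)cc1Oc1c(OCOC)cc(OC(C)=O)cc1CCCCC
F7 | step 6 | methyl 2-[4-acetoxy-2-(methoxymethoxy)-6-pentylphenoxy]-4-hydroxy-6-methylbenzoate | COC(=O)c1c(C)cc(O)cc1Oc1c(OCOC)cc(OC(C)=O)cc1CCCCC
F8 | step 6 | methyl 2-[4-acetoxy-2-(methoxymethoxy)-6-pentylphenoxy]-4-(methoxymethoxy)-6-methylbenzoate | COC(=O)c1c(C)cc(OCOC)cc1Oc1c(OCOC)cc(OC(C)=O)cc1CCCCC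
F9 | step 9 | hexanal | CCCCCC=O
F10 | step 9 | methyl 2-(2-hydroxyheptyl)-4-(methoxymethoxy)-6-[4-methoxy-2-(methoxymethoxy)-6-pentylphenoxy]benzoate (racemic) | CCCCCC(O)Cc1cc(OCOC)cc(Oc2c(OCOC)cc(OC)cc2CCCCC)c1C(=O)OC
F11 | step 10 | 6-(methoxymethoxy)-8-[4-methoxy-2-(methoxymethoxy)-6-pentylphenoxy]-3-pentyl-1H-isochromen-1-one | CCCCCc1cc2cc(OCOC)cc(Oc3c(OCOC)cc(OC)cc3CCCCC)c2c(=O)o1
F12 | step 4 | 2-fluoro-6-methylbenzaldehyde | Cc1cccc(F)c1C=O
F13 | step 4 | 2-[2-(methoxymethoxy)-6-pentylphenoxy]-6-methylbenzaldehyde | O=Cc1c(C)cccc1Oc1c(OCOC)cccc1CCCCC
F14 | step 4 | 2-[2-(methoxymethoxy)-6-pentylphenoxy]-6-methylbenzoic acid | OC(=O)c1c(C)cccc1Oc1c(OCOC)cccc1CCCCC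
A1 | alternative 1 | N,N-diethyl-4-(methoxymethoxy)-2-methyl-6-(2-oxopropoxy)benzamide | CC(=O)COc1cc(OCOC)cc(C)c1C(=O)N(CC)CC
A2 | alternative 1 | methyl (E)-oct-2-enoate | CCCCC/C=C/C(=O)OC
A3 | alternative 1 | N,N-diethyl-2-[(trans-2,4-dioxo-6-pentylcyclohexyl)oxy]-4-(methoxymethoxy)-6-methylbenzamide (racemic) | CCCCC[C@@H]1CC(=O)CC(=O)[C@H]1Oc1cc(OCOC)cc(C)c1C(=O)N(CC)CC
A4 | alternative 2 | 4-(benzyloxy)-2-[2-(benzyloxy)-4-methoxy-6-pentylphenoxy]benzoic acid | OC(=O)c1ccc(OCc2ccccc2)cc1Oc1c(OCc2ccccc2)cc(OC)cc1CCCCC
A5 | alternative 2 | 1-[dimethyl(oxo)-λ6-sulfanylidene]heptan-2-one | CCCCCC(=O)C=S(C)(C)=O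
A6 | alternative 2 | 6-(benzyloxy)-8-[2-(benzyloxy)-4-methoxy-6-pentylphenoxy]-3-pentyl-1H-isochromen-1-one | CCCCCc1cc2cc(OCc3ccccc3)cc(Oc3c(OCc4ccccc4)cc(OC)cc3CCCCC)c2c(=O)o1
A7 | alternative 3 | methyl 2-{[(1E)-2-(2-diazoacetyl)hept-1-en-1-yl]oxy}-4-(methoxymethoxy)-6-methylbenzoate | COC(=O)c1c(C)cc(OCOC)cc1O/C=C(\CCCCC)C(=O)C=[N+]=[N-]
A8 | alternative 3 | methoxyacetylene | COC#C
A9 | alternative 3 | methyl 2-(2-hydroxy-4-methoxy-6-pentylphenoxy)-4-(methoxymethoxy)-6-methylbenzoate | COC(=O)c1c(C)cc(OCOC)cc1Oc1c(O)cc(OC)cc1CCCCC
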